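**Retrosynthetic overview**
- C2–O ester bond: made last on the skeleton by a palladium-catalysed allylic C–H acyloxylation that joins the terpenoid alkene-alcohol to O-acetylisovanillic acid; deacetylation ends the route.
- C9 tertiary carbinol: methyl addition to the cis-fused bicyclic C9 ketone from its convex face.
- Ring B (formed second): C7=C8 ring-closing metathesis of a dienol (C8–C9 from vinyl Grignard addition), then alkene hydrogenation and alcohol oxidation.
- Ring A (formed first): enantioselective organocatalytic Diels–Alder reaction of acrolein with a triene (C1–C2 and C4a–C9a bonds); the triene comes from Takai iodoolefination and Negishi coupling (C3–C4 bond).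
- Aryl acid: catechol, then methylation, acetylation, para-bromination, palladium-catalysed hydroxycarbonylation and O-acetylation.

Assumption: atom labels C1–C9a follow the benzo[7]annulene numbering of the target's terpenoid part (C2 ester carbinol, C3 methyl-bearing alkene carbon, C5 gem-dimethyl carbon, C9 tertiary carbinol; ring A = cyclohexene, ring B = cycloheptane; α = face of H4a and H9a).

**Route**

Step 1
Reactants: 1 2,2-dimethylpent-4-enal
Product: 2 (E)-1-iodo-3,3-dimethylhexa-1,5-diene
Conditions: CrCl2 (6 equiv), CHI3 (2 equiv), THF, 0 °C to rt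
Reagents that add atoms: iodoform, IC(I)I
Why: Takai iodoolefination: the geminal dichromium species from CHI3 and CrCl2 adds to the non-enolisable α-quaternary aldehyde and eliminates to give the (E)-iodoalkene selectively.

Step 2
Reactants: 2 (E)-1-iodo-3,3-dimethylhexa-1,5-diene; 3 isopropenylmagnesium bromide
Product: 5 (3E)-2,5,5-trimethylocta-1,3,7-triene, via isopropenylzinc chloride 4 (not isolated)
Conditions: 3, ZnCl2, THF, 0 °C; then 2, Pd(PPh3)4 (3 mol %), rt
Reagents that add atoms: none
Why: Negishi cross-coupling: zerovalent palladium inserts into the alkenyl C–I bond, and transmetalation from the alkenylzinc followed by reductive elimination forms the C3–C4 bond with retention of the E geometry.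

Step 3
Reactants: 5 (3E)-2,5,5-trimethylocta-1,3,7-triene; 6 acrolein
Product: 7 (1R,2S)-4-methyl-2-(2-methylpent-4-en-2-yl)cyclohex-3-ene-1-carbaldehyde
Conditions: (5S)-5-benzyl-2,2,3-trimethylimidazolidin-4-one·HCl (20 mol %), MeCN/H2O (95:5), 0 °C to rt
Reagents that add atoms: none
Why: Organocatalytic enantioselective Diels–Alder reaction through the iminium ion of acrolein: the benzyl group of the (5S) catalyst blocks one face so the diene adds to the Si face of the α-carbon (C9a becomes R), the 1-alkyl and 3-methyl groups of the diene both direct the "ortho/para" regiochemistry, and the endo transition state places H4a and H9a cis.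

Step 4
Reactants: 7 (1R,2S)-4-methyl-2-(2-methylpent-4-en-2-yl)cyclohex-3-ene-1-carbaldehyde
Product: 8 1-[(1R,2S)-4-methyl-2-(2-methylpent-4-en-2-yl)cyclohex-3-en-1-yl]prop-2-en-1-ol (both carbinol epimers)
Conditions: CH2=CHMgBr, THF, −78 °C; then aq NH4Cl
Reagents that add atoms: vinylmagnesium bromide, C=C[Mg]Br
Why: Grignard 1,2-addition to the aldehyde at −78 °C does not epimerise the α-stereocentre, and the new carbinol centre (a mixture) is removed by oxidation in step 7.

Step 5
Reactants: 8 1-[(1R,2S)-4-methyl-2-(2-methylpent-4-en-2-yl)cyclohex-3-en-1-yl]prop-2-en-1-ol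
Product: 9 (4aS,9aR)-3,5,5-trimethyl-2,4a,5,6,9,9a-hexahydro-1H-benzo[7]annulen-9-ol (both C9 epimers)
Conditions: second-generation Grubbs catalyst RuCl2(=CHPh)(PCy3)(H2IMes) (5 mol %), CH2Cl2 (5 mM), 40 °C
Reagents that add atoms: none
Why: Ring-closing olefin metathesis: the two terminal alkenes held cis on ring A, with the gem-dimethyl group in the tether, close the seven-membered ring B by loss of ethylene while the trisubstituted ring A alkene does not react.

Step 6
Reactants: 9 (4aS,9aR)-3,5,5-trimethyl-2,4a,5,6,9,9a-hexahydro-1H-benzo[7]annulen-9-ol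
Product: 10 (4aS,9aR)-3,5,5-trimethyl-2,4a,5,6,7,8,9,9a-octahydro-1H-benzo[7]annulen-9-ol (both C9 epimers)
Conditions: H2 (1 atm), RhCl(PPh3)3 (5 mol %), benzene, rt
Reagents that add atoms: none
Why: Homogeneous hydrogenation with RhCl(PPh3)3 reduces the cis-disubstituted C7=C8 alkene and leaves the trisubstituted C3=C4 alkene untouched.

Step 7
Reactants: 10 (4aS,9aR)-3,5,5-trimethyl-2,4a,5,6,7,8,9,9a-octahydro-1H-benzo[7]annulen-9-ol
Product: 11 (4aS,9aR)-3,5,5-trimethyl-1,2,4a,5,6,7,8,9a-octahydro-9H-benzo[7]annulen-9-one
Conditions: Dess–Martin periodinane, pyridine, CH2Cl2, 0 °C to rt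
Reagents that add atoms: none
Why: Dess–Martin oxidation of the secondary alcohol under pyridine-buffered conditions that do not epimerise C9a.

Step 8
Reactants: 11 (4aS,9aR)-3,5,5-trimethyl-1,2,4a,5,6,7,8,9a-octahydro-9H-benzo[7]annulen-9-one
Product: 12 (4aS,9S,9aR)-3,5,5,9-tetramethyl-2,4a,5,6,7,8,9,9a-octahydro-1H-benzo[7]annulen-9-ol
Conditions: MeMgBr, CeCl3, THF, −78 to 0 °C; then aq NH4Cl
Reagents that add atoms: methylmagnesium bromide, C[Mg]Br
Why: Imamoto organocerium 1,2-addition, whose low basicity avoids enolisation toward C9a; the methyl group enters from the convex α face (away from ring A), so the C9 hydroxyl is β and the centre is S.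

Step 9
Reactants: 13 catechol
Product: 14 2-methoxyphenol
Conditions: MeI (0.9 equiv), K2CO3, acetone, reflux
Reagents that add atoms: iodomethane, CI
Why: Williamson ether synthesis with a slight deficit of MeI gives mainly the monomethyl ether, which is separated from catechol and veratrole by acid–base extraction.

Step 10
Reactants: 14 2-methoxyphenol
Product: 15 2-methoxyphenyl acetate
Conditions: Ac2O, pyridine, DMAP (cat.), CH2Cl2, rt
Reagents that add atoms: acetic anhydride, CC(=O)OC(C)=O
Why: DMAP-catalysed O-acetylation turns the phenol into an acetoxy group that is a much weaker donor than methoxy and so steers the next bromination.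

Step 11
Reactants: 15 2-methoxyphenyl acetate
Product: 16 5-bromo-2-methoxyphenyl acetate
Conditions: NBS, MeCN, rt
Reagents that add atoms: N-bromosuccinimide, O=C1CCC(=O)N1Br
Why: Electrophilic aromatic bromination occurs para to the strongly donating methoxy group (C5) and not para to the deactivated acetoxy group.

Step 12
Reactants: 16 5-bromo-2-methoxyphenyl acetate
Product: 18 3-hydroxy-4-methoxybenzoic acid, via 5-bromo-2-methoxyphenol 17 (not isolated)
Conditions: CO (1 atm), Pd(OAc)2 (2 mol %), Xantphos (3 mol %), K2CO3, 1,4-dioxane/H2O, 90 °C; then aq HCl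
Reagents that add atoms: carbon monoxide, [C-]#[O+]; water, O
Why: Palladium-catalysed hydroxycarbonylation of the aryl bromide (oxidative addition to zerovalent palladium, CO insertion, hydrolysis of the acylpalladium) follows fast saponification of the aryl acetate by aqueous K2CO3.

Step 13
Reactants: 18 3-hydroxy-4-methoxybenzoic acid
Product: 19 3-acetoxy-4-methoxybenzoic acid
Conditions: Ac2O (1.3 equiv), aq NaOH, 0 °C; then aq HCl
Reagents that add atoms: acetic anhydride, CC(=O)OC(C)=O
Why: Schotten–Baumann acetylation of the phenoxide in water, where the carboxylate is not durably acylated, gives the O-acetyl acid on acidification.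

Step 14
Reactants: 12 (4aS,9S,9aR)-3,5,5,9-tetramethyl-2,4a,5,6,7,8,9,9a-octahydro-1H-benzo[7]annulen-9-ol; 19 3-acetoxy-4-methoxybenzoic acid
Product: 20 (2R,4aS,9S,9aR)-9-hydroxy-3,5,5,9-tetramethyl-2,4a,5,6,7,8,9,9a-octahydro-1H-benzo[7]annulen-2-yl 3-acetoxy-4-methoxybenzoate
Conditions: Pd(OAc)2 (10 mol %), PhS(O)CH2CH2S(O)Ph (10 mol %), 2,6-dimethyl-1,4-benzoquinone (2 equiv), 19 (1.5 equiv), iPr2NEt (0.5 equiv), 1,4-dioxane, 45 °C
Reagents that add atoms: none
Why: Proposed new method: diastereoselective intermolecular allylic C–H acyloxylation of a trisubstituted cycloalkene with a near-stoichiometric arenecarboxylic acid, in which divalent palladium carboxylate binds the C3=C4 alkene on the open α face (the β face is screened by the C5 gem-dimethyl group and ring B), carboxylate-assisted cleavage of the pseudoaxial α C2–H gives the C2–C3–C4 π-allyl complex, and quinone-induced inner-sphere C–O reductive elimination at the less hindered terminus C2 (C4 is flanked by C4a and C5) delivers the ester on the same α face and sets C2 as R; the closest known reactions are the Pd(OAc)2/bis-sulfoxide/benzoquinone allylic C–H esterification of terminal alkenes with complex acids and the Pd(OAc)2/benzoquinone allylic acetoxylation of cyclohexene in acetic acid.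

Step 15
Reactants: 20 (2R,4aS,9S,9aR)-9-hydroxy-3,5,5,9-tetramethyl-2,4a,5,6,7,8,9,9a-octahydro-1H-benzo[7]annulen-2-yl 3-acetoxy-4-methoxybenzoate
Product: 21 (2R,4aS,9S,9aR)-9-hydroxy-3,5,5,9-tetramethyl-2,4a,5,6,7,8,9,9a-octahydro-1H-benzo[7]annulen-2-yl 3-hydroxy-4-methoxybenzoate
Conditions: NH3 (7 M in MeOH), 0 °C
Reagents that add atoms: none
Why: Ammonolysis of the aryl acetate, which is far more electrophilic than the hindered secondary alkyl benzoate, frees the phenol without touching the stereocentres or the tertiary alcohol.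

**Compound list**
1 | 2,2-dimethylpent-4-enal | O=CC(C)(C)CC=C | starting material
2 | (E)-1-iodo-3,3-dimethylhexa-1,5-diene | I/C=C/C(C)(C)CC=C | intermediate
3 | isopropenylmagnesium bromide | C=C(C)[Mg]Br | starting material
4 | isopropenylzinc chloride | C=C(C)[Zn]Cl | intermediate (not isolated)
5 | (3E)-2,5,5-trimethylocta-1,3,7-triene | CC(=C)/C=C/C(C)(C)CC=C | intermediate
6 | acrolein | C=CC=O | starting material
7 | (1R,2S)-4-methyl-2-(2-methylpent-4-en-2-yl)cyclohex-3-ene-1-carbaldehyde | C1C[C@@H](C=O)[C@H](C=C1C)C(C)(C)CC=C | intermediate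
8 | 1-[(1R,2S)-4-methyl-2-(2-methylpent-4-en-2-yl)cyclohex-3-en-1-yl]prop-2-en-1-ol (both carbinol epimers) | C1C[C@@H](C(O)C=C)[C@H](C=C1C)C(C)(C)CC=C | intermediate
9 | (4aS,9aR)-3,5,5-trimethyl-2,4a,5,6,9,9a-hexahydro-1H-benzo[7]annulen-9-ol (both C9 epimers) | C1C[C@@H]2[C@H](C=C1C)C(C)(C)CC=CC2O | intermediate
10 | (4aS,9aR)-3,5,5-trimethyl-2,4a,5,6,7,8,9,9a-octahydro-1H-benzo[7]annulen-9-ol (both C9 epimers) | C1C[C@@H]2[C@H](C=C1C)C(C)(C)CCCC2O | intermediate
11 | (4aS,9aR)-3,5,5-trimethyl-1,2,4a,5,6,7,8,9a-octahydro-9H-benzo[7]annulen-9-one | C1C[C@@H]2[C@H](C=C1C)C(C)(C)CCCC2=O | intermediate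
12 | (4aS,9S,9aR)-3,5,5,9-tetramethyl-2,4a,5,6,7,8,9,9a-octahydro-1H-benzo[7]annulen-9-ol | C1C[C@@H]2[C@H](C=C1C)C(C)(C)CCC[C@]2(C)O | intermediate
13 | catechol | Oc1ccccc1O | starting material
14 | 2-methoxyphenol | COc1ccccc1O | intermediate
15 | 2-methoxyphenyl acetate | COc1ccccc1OC(C)=O | intermediate
16 | 5-bromo-2-methoxyphenyl acetate | COc1ccc(Br)cc1OC(C)=O | intermediate
17 | 5-bromo-2-methoxyphenol (present as its potassium salt) | COc1ccc(Br)cc1O | intermediate (not isolated)
18 | 3-hydroxy-4-methoxybenzoic acid | COc1ccc(C(=O)O)cc1O | intermediate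
19 | 3-acetoxy-4-methoxybenzoic acid | COc1ccc(C(=O)O)cc1OC(C)=O | intermediate
20 | (2R,4aS,9S,9aR)-9-hydroxy-3,5,5,9-tetramethyl-2,4a,5,6,7,8,9,9a-octahydro-1H-benzo[7]annulen-2-yl 3-acetoxy-4-methoxybenzoate | COc1ccc(C(=O)O[C@@H]2C[C@@H]3[C@H](C=C2C)C(C)(C)CCC[C@]3(C)O)cc1OC(C)=O | intermediate
21 | (2R,4aS,9S,9aR)-9-hydroxy-3,5,5,9-tetramethyl-2,4a,5,6,7,8,9,9a-octahydro-1H-benzo[7]annulen-2-yl 3-hydroxy-4-methoxybenzoate | COc1ccc(C(=O)O[C@@H]2C[C@@H]3[C@H](C=C2C)C(C)(C)CCC[C@]3(C)O)cc1O | target

**Step count**
Total steps: 15. Longest linear sequence: 10 (steps 1–8, 14, 15); steps 9–13 form the aryl branch.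

**Steps most likely to fail**

Step 14 (the proposed new C–H acyloxylation). Risks: C–H cleavage at the C3 methyl or at C4a instead of C2, slow reaction of the internal alkene, ester delivery to the β face, or attack of the free C9 hydroxyl on the π-allyl complex. The fallback uses known chemistry, sets out from 12 and comes back at 20. Riley allylic hydroxylation of 12 with catalytic SeO2 and t-BuOOH in CH2Cl2 (ene reaction then 2,3-sigmatropic shift) oxidises the ring CH2 next to the more substituted alkene carbon. It delivers oxygen on the α face that the reagent attacks, giving (2R,4aS,9S,9aR)-3,5,5,9-tetramethyl-2,4a,5,6,7,8,9,9a-octahydro-1H-benzo[7]annulene-2,9-diol F1. Steglich esterification of F1 with 19 (EDC·HCl, DMAP, CH2Cl2) acylates only the secondary allylic hydroxyl and gives 20.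

Step 3 (Diels–Alder reaction with a diene carrying a tertiary alkyl group at its terminus). Risks: low rate, eroded endo selectivity or eroded enantioselectivity.

Step 8 (facial selectivity of the methyl addition at C9). If the methyl group enters from the β face and the C9 epimer forms, the polarity of the C9 construction is reversed; this fallback sets out from 11 and comes back at 12. Wittig methylenation (Ph3PCH3Br, KOtBu, THF) gives (4aS,9aR)-3,5,5-trimethyl-9-methylidene-2,4a,5,6,7,8,9,9a-octahydro-1H-benzo[7]annulene F2. Markovnikov oxymercuration–demercuration (Hg(OAc)2, THF/H2O; then NaBH4, NaOH) is selective for the 1,1-disubstituted alkene over the trisubstituted ring A alkene. Water then attacks C9 from the face that the organometallic reagent preferred, so the hydroxyl ends up β and the new methyl α, as in 12.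

**Further compounds**
F1 | step 14 | (2R,4aS,9S,9aR)-3,5,5,9-tetramethyl-2,4a,5,6,7,8,9,9a-octahydro-1H-benzo[7]annulene-2,9-diol | O[C@@H]1C[C@@H]2[C@H](C=C1C)C(C)(C)CCC[C@]2(C)O
F2 | step 8 | (4aS,9aR)-3,5,5-trimethyl-9-methylidene-2,4a,5,6,7,8,9,9a-octahydro-1H-benzo[7]annulene | C1C[C@@H]2[C@H](C=C1C)C(C)(C)CCCC2=C
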